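**The leftover.** What the target does not take of the charge that reacts is lost to side products, and in the cedar run that leftover is large. Its last three readings, from 8.00 h to 15.0 h, average 27.3% and spread about as a repeat would, so 72.7% of the charge went elsewhere.

common to all: gas 38 mM (held)

| flask | solid substrate | temperature | remark | time |
|---|---|---|---|---|
| cedar | 0.11 M | 110 °C | run made earlier |  |
| Thursday's | 0.10 M | 110 °C |  | 25 h |
| Monday's | 0.050 M | 130 °C |  | 25 h |
| Saturday's | 0.10 M | 130 °C |  | 25 h |
| Wednesday's | 0.050 M | 110 °C |  | 25 h |

cedar run (percent of the solid substrate charged): time / h: target / % = 1.33: 5; 4.00: 24; 8.00: 26; 10.0: 29; 15.0: 27

(standard deviation of a reading: 1.5 percentage points)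

- in percentages every species weighs as the solid substrate in it: one side product B counts as two
- as a solid, counted per litre of solution: solid substrate
- at the start none of reagent is dissolved
- candidate steps: starting material + reagent -> target; starting material -> side product A; 2 starting material -> side product B; gas <-> reagent; solid substrate <-> starting material
- at the start none of the solid substrate is in solution
- what has only dissolved of solid substrate counts as not reacted
- the earlier runs do not show what temperature does; that part of a forecast is a guess

- ranking by amount of target, in percent of the solid substrate charged, from high to low, at 25 h (Thursday's / Monday's / Saturday's / Wednesday's)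
- the amount of target, in percent of the solid substrate charged of the flask you put first, at 25 h
- the amount of target, in percent of the solid substrate charged of the flask you put last, at 25 h

**The ratio.** We carry one number read off the cedar readings, 2.66, the loss ratio: charge lost to side products per unit of charge made into target. It is a selectivity factor turned upside down. At equal [reagent], the side product A part of it does not change with [starting material], while the side product B part grows in step with [starting material].

**Two extremes.** Suppose the loss is side product A. Then the ratio stays, and Wednesday's gives 27.3%. Suppose instead the loss is side product B and [starting material] follows the charge. Then the ratio shrinks to 1.21, and Wednesday's gives 45.2%.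

**Our estimate.** Splitting the cedar loss evenly between side product A and side product B gives 34.1% for Wednesday's. We expect somewhat less: the cedar target climbs over hours (5% at 1.33 h, 24% at 4.00 h), which may mean a solid that feeds slowly, and then [starting material] need not follow the charge in full. We expect Thursday's between 27.3% and 29.3%, so we rank Wednesday's above it and leave 130 °C unreckoned.

**The forecast.** It ranks Wednesday's > Monday's > Thursday's > Saturday's, from 38% down to 23%, a top above our estimate: “Halving the loading lowers dissolved starting material, which disfavours second-order B.”

**The result.** The flasks rank Wednesday's > Thursday's > Saturday's > Monday's, from 30.4% down to 16.8%.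

    starting material + reagent → target (k = 0.458 M⁻¹ min⁻¹, Ea = 87.0 kJ mol⁻¹)
    starting material → side product A (k = 0.00765 min⁻¹, Ea = 117 kJ mol⁻¹)
    2 starting material → side product B (k = 0.120 M⁻¹ min⁻¹, Ea = 63.0 kJ mol⁻¹)
    gas ⇌ reagent, rate k4*(csat - [reagent]) (kL = 0.00748 min⁻¹)
    solid substrate ⇌ starting material, rate k5*(cs5 - [starting material]) while solid is left; crystals form when [starting material] > cs5 (solubility = 0.0800 M, k = 0.0150 min⁻¹)
    (constants at 110 °C)

**The neighbour.** Wednesday's loss ratio is 2.29, against the 2.66 read for cedar. It splits into 1.44 for side product A and a smaller 0.854 for side product B. For a neighbour of Wednesday's charged with 0.020 M, we hold the first part and shrink the correction with the charge to 0.342. The ratio becomes 1.78 and the target 36.0%. That neighbour gives 35.0% at 25.0 h.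

The runs were generated by integration on assumed constants; the scatter is artificial.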